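**Retrosynthetic overview**

- The route rests on ring C of the flavanone half (O1, C2, C3, C4, C4a, C8a). It is a 2-aryl-2,3-dihydropyran-4-one fused to ring A through C4a–C8a, so C2–C3, O1–C8a and the only stereocentre, C2, are cut back to a benzaldehyde and Danishefsky's diene (catalytic enantioselective hetero-Diels–Alder) before flavanone ring A exists.
- Flavanone ring A (C5–C8) is then grown on C4a/C8a. C8a–C8 comes from a vinylogous Mukaiyama–Michael addition of a dioxinone dienol ether, C8a is re-oxidised by Saegusa–Ito oxidation, and C4a–C5 is closed through a thermally generated acylketene. Aromatisation is then a tautomerisation, needs no dehydrogenation, and O1 cannot be lost by β-elimination.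
- The aldehyde carries the whole tri-O-benzylkaempferol unit. Its C3–O–aryl bond is made by Williamson etherification of an α-bromo ketone and its pyranone ring by Baker–Venkataraman rearrangement and cyclodehydration, from 2,4,6-trihydroxyacetophenone.
- Ring order: flavone ring C, then flavanone ring C (key step), then flavanone ring A. The end game is 7-O-methylation and hydrogenolysis of three benzyl ethers.

Key step: step 8

Abbreviation used in names: TBK = 5,7-bis(benzyloxy)-2-[4-(benzyloxy)phenyl]-4-oxo-4H-chromen-3-yl (tri-O-benzylkaempferol bound through O-3); "TBK-oxy" is this group attached through its C3 oxygen.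

Assumption: the (S)-BINOL–Ti(OiPr)4 catalyst is taken to direct the diene to the Si face of the aldehyde, as this catalyst family does with other nucleophiles; if the sense proves opposite, (R)-BINOL is used and nothing else changes.

**Route**

Step 1
Reactants: 1 2,4,6-trihydroxyacetophenone
Product: 2 1-[2,4-bis(benzyloxy)-6-hydroxyphenyl]ethanone
Conditions: BnBr (2.1 equiv), K2CO3 (2.2 equiv), DMF, rt
Reagents that add atoms: benzyl bromide, BrCc1ccccc1
Why: Williamson etherification of the two free phenols; the third OH is hydrogen-bonded to the acetyl carbonyl and should stay untouched with two equivalents of halide.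

Step 2
Reactants: 2 1-[2,4-bis(benzyloxy)-6-hydroxyphenyl]ethanone; 3 4-(benzyloxy)benzoyl chloride
Product: 4 2-acetyl-3,5-bis(benzyloxy)phenyl 4-(benzyloxy)benzoate
Conditions: pyridine, DMAP (cat.), CH2Cl2, 0 °C to rt
Reagents that add atoms: none
Why: O-acylation of the chelated phenol (first stage of the Baker–Venkataraman sequence), done now so that the ortho phenol cannot close a benzofuranone on the α-bromo ketone made in step 3.

Step 3
Reactants: 4 2-acetyl-3,5-bis(benzyloxy)phenyl 4-(benzyloxy)benzoate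
Product: 5 3,5-bis(benzyloxy)-2-(bromoacetyl)phenyl 4-(benzyloxy)benzoate
Conditions: CuBr2 (2.1 equiv), EtOAc/CHCl3 (1:1), reflux
Reagents that add atoms: CuBr2, [Cu+2].[Br-].[Br-]
Why: α-bromination of an aryl methyl ketone with CuBr2 runs through the copper enolate and should prefer the acetyl group to the alkoxy-rich ring.

Step 4
Reactants: 6 4-hydroxybenzaldehyde
Product: 7 4-(1,3-dioxolan-2-yl)phenol
Conditions: ethylene glycol (3 equiv), TsOH·H2O (cat.), toluene, reflux, Dean–Stark; Et3N quench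
Reagents that add atoms: ethylene glycol, OCCO
Why: acid-catalysed acetalisation with azeotropic removal of water masks the aldehyde against the enolate chemistry of steps 5 and 6.

Step 5
Reactants: 5 3,5-bis(benzyloxy)-2-(bromoacetyl)phenyl 4-(benzyloxy)benzoate; 7 4-(1,3-dioxolan-2-yl)phenol
Product: 8 3,5-bis(benzyloxy)-2-{[4-(1,3-dioxolan-2-yl)phenoxy]acetyl}phenyl 4-(benzyloxy)benzoate
Conditions: K2CO3 (1.5 equiv), acetone, rt
Reagents that add atoms: none
Why: Williamson etherification: SN2 displacement at an α-bromo ketone by a phenoxide is fast at room temperature and should outrun attack on the hindered aryl ester.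

Step 6
Reactants: 8 3,5-bis(benzyloxy)-2-{[4-(1,3-dioxolan-2-yl)phenoxy]acetyl}phenyl 4-(benzyloxy)benzoate
Product: 9 1-[2,4-bis(benzyloxy)-6-hydroxyphenyl]-3-[4-(benzyloxy)phenyl]-2-[4-(1,3-dioxolan-2-yl)phenoxy]propane-1,3-dione (racemic at C2)
Conditions: LiN(SiMe3)2 (2.5 equiv), THF, −78 to 0 °C; sat. NH4Cl
Reagents that add atoms: none
Why: Baker–Venkataraman rearrangement: the α-aryloxy ketone enolate attacks the neighbouring aryl ester through a six-membered transition state and the aroyl group moves from O to C, the acetal being inert to base.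

Step 7
Reactants: 9 1-[2,4-bis(benzyloxy)-6-hydroxyphenyl]-3-[4-(benzyloxy)phenyl]-2-[4-(1,3-dioxolan-2-yl)phenoxy]propane-1,3-dione
Product: 10 4-(TBK-oxy)benzaldehyde, i.e. 4-{[5,7-bis(benzyloxy)-2-(4-benzyloxyphenyl)-4-oxo-4H-chromen-3-yl]oxy}benzaldehyde
Conditions: NaOAc, AcOH, 100 °C; then 1 M HCl, THF, rt
Reagents that add atoms: water, O
Why: acid cyclodehydration of the 2-hydroxyaryl 1,3-diketone closes the flavone pyranone ring (6-exo-trig hemiketal, then loss of water) and aqueous acid then hydrolyses the acetal, strong hot acid being avoided to keep the acid-labile 5-O-benzyl ether.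

Step 8
Reactants: 10 4-(TBK-oxy)benzaldehyde; 11 Danishefsky's diene, (E)-1-methoxy-3-(trimethylsilyloxy)buta-1,3-diene
Product: 13 (2S)-2-[4-(TBK-oxy)phenyl]-2,3-dihydro-4H-pyran-4-one, via silyl aldol adduct 12 (not isolated)
Conditions: (S)-BINOL (40 mol%), Ti(OiPr)4 (20 mol%), CF3CO2H (cat.), 4 Å MS, CH2Cl2/Et2O, −20 °C, slow addition of 11 (1.5 equiv); then CF3CO2H, CH2Cl2, 0 °C
Reagents that add atoms: none
Why: The BINOLate of tetravalent titanium binds the aldehyde oxygen and the unsubstituted diene terminus attacks the carbonyl carbon (Mukaiyama aldol mode of the hetero-Diels–Alder reaction), forming C2–C3 and adduct 12; acid then makes the C2 oxygen add to the methoxy-bearing enone carbon in a 6-endo-trig addition–elimination that forms O1–C8a, closes ring C and expels methanol and the silyl group. The closest known reaction is the BINOL–titanium-catalysed hetero-Diels–Alder reaction of Danishefsky's diene with aromatic aldehydes, para-alkoxy ones included. The C2 stereocentre is set by the chiral ligand alone, which shields one face of the bound aldehyde so that the diene should add to the Si face and give (S). Regiochemistry follows from the polarised diene, and chemoselectivity from the aldehyde being the only carbon electrophile, since the flavone C2 is fully substituted and conjugated to two donor rings. The flavone carbonyl is a strong Lewis base and will hold part of the titanium, but the catalyst must in any case turn over beside the vinylogous-ester product of similar basicity, so the raised loading and slow diene addition should keep the catalysed path ahead of the background reaction. The product is a vinylogous ester whose C2–O1 bond is not broken in any later step.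

Step 9
Reactants: 14 2,2,6-trimethyl-4H-1,3-dioxin-4-one
Product: 15 trimethyl[(2,2-dimethyl-6-methylidene-6H-1,3-dioxin-4-yl)oxy]silane
Conditions: LiN(iPr)2 (1.1 equiv), THF, −78 °C; Me3SiCl, −78 °C to rt; distillation
Reagents that add atoms: chlorotrimethylsilane, C[Si](C)(C)Cl
Why: kinetic γ-deprotonation of the vinylogous ester and O-silylation give the silyl dienol ether, a standard vinylogous acetoacetate nucleophile.

Step 10
Reactants: 13 (2S)-2-[4-(TBK-oxy)phenyl]-2,3-dihydro-4H-pyran-4-one; 15 trimethyl[(2,2-dimethyl-6-methylidene-6H-1,3-dioxin-4-yl)oxy]silane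
Product: 16 (2S,6R)-6-[(2,2-dimethyl-4-oxo-4H-1,3-dioxin-6-yl)methyl]-2-[4-(TBK-oxy)phenyl]-4-(trimethylsilyloxy)-3,6-dihydro-2H-pyran (2,6-trans expected; either C6 epimer serves)
Conditions: Me3SiOTf (1.2 equiv), 15 (1.5 equiv), CH2Cl2, −78 °C; Et3N, then cold aq. NaHCO3; crude used at once
Reagents that add atoms: none
Why: vinylogous Mukaiyama–Michael addition: O-silylation of the vinylogous ester gives a cyclic oxocarbenium ion that the dienol ether should attack through its terminal CH2 at C6 (C8a of the target), axially and anti to the C2 aryl group, leaving the silyl group on O4 as a regiodefined enol ether, while the fully substituted flavone C2 is too hindered to compete and the low temperature guards the benzylic C2–O1 bond.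

Step 11
Reactants: 16 (2S,6R)-6-[(2,2-dimethyl-4-oxo-4H-1,3-dioxin-6-yl)methyl]-2-[4-(TBK-oxy)phenyl]-4-(trimethylsilyloxy)-3,6-dihydro-2H-pyran
Product: 17 (2S)-6-[(2,2-dimethyl-4-oxo-4H-1,3-dioxin-6-yl)methyl]-2-[4-(TBK-oxy)phenyl]-2,3-dihydro-4H-pyran-4-one
Conditions: Pd(OAc)2 (1.1 equiv), MeCN, rt
Reagents that add atoms: none
Why: Saegusa–Ito oxidation: the palladium enolate at C5 can lose only the β-hydrogen on C6, which restores the vinylogous ester with the side chain on C6, removes the transient C6 centre and raises C8a to the oxidation level of an aromatic carbon before ring A is closed.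

Step 12
Reactants: 17 (2S)-6-[(2,2-dimethyl-4-oxo-4H-1,3-dioxin-6-yl)methyl]-2-[4-(TBK-oxy)phenyl]-2,3-dihydro-4H-pyran-4-one
Product: 19 (2S)-5,7-dihydroxy-2-[4-(TBK-oxy)phenyl]-2,3-dihydro-4H-chromen-4-one, via acylketene 18 (not isolated)
Conditions: toluene (0.005 M), 110 °C
Reagents that add atoms: none
Why: Proposed new method: thermal retro-[4+2] loss of acetone from the dioxinone gives acylketene 18, whose C7 ketone enolises towards C8 to make a dienylketene (C5=C6, C7=C8, C8a=C4a); 6π-electrocyclisation, or equally direct attack of the enol-ether carbon C4a on the ketene carbon, forms C4a–C5 and tautomerisation gives the 5,7-dihydroxy ring A under neutral conditions that leave C2 alone; the closest known reactions are the dienylketene electrocyclisation of the Danheiser benzannulation and the trapping of dioxinone-derived acylketenes by nucleophiles; the aldol closure onto C4 would need a bridgehead alkene, O1 is locked in the enol ether so no pyranone can form, and high dilution should suppress ketene dimerisation.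

Step 13
Reactants: 19 (2S)-5,7-dihydroxy-2-[4-(TBK-oxy)phenyl]-2,3-dihydro-4H-chromen-4-one
Product: 20 (2S)-5-hydroxy-7-methoxy-2-[4-(TBK-oxy)phenyl]-2,3-dihydro-4H-chromen-4-one
Conditions: MeOH (1.2 equiv), PPh3 (1.2 equiv), DIAD (1.2 equiv), THF, 0 °C to rt
Reagents that add atoms: methanol, CO
Why: Mitsunobu etherification should pick the acidic 7-OH while the 5-OH stays locked in its hydrogen bond to the C4 carbonyl, and no free base is present that could open the flavanone to a chalcone and racemise C2.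

Step 14
Reactants: 20 (2S)-5-hydroxy-7-methoxy-2-[4-(TBK-oxy)phenyl]-2,3-dihydro-4H-chromen-4-one
Product: 21 (2S)-2-(4-{[5,7-dihydroxy-2-(4-hydroxyphenyl)-4-oxo-4H-chromen-3-yl]oxy}phenyl)-5-hydroxy-7-methoxy-2,3-dihydro-4H-chromen-4-one (CNP0173006.1)
Conditions: H2 (1 atm), Pd/C (10%), EtOAc/THF, rt, stopped at three equivalents of H2
Reagents that add atoms: none
Why: catalytic hydrogenolysis of the three benzyl aryl ethers under neutral conditions should spare the diaryl ether, both carbonyl groups and the cyclic C2–O1 aryl ether, and cannot epimerise C2.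

**Compound list**

1 | 2,4,6-trihydroxyacetophenone | CC(=O)c1c(O)cc(O)cc1O | starting material
2 | 1-[2,4-bis(benzyloxy)-6-hydroxyphenyl]ethanone | CC(=O)c1c(O)cc(OCc2ccccc2)cc1OCc1ccccc1 | intermediate
3 | 4-(benzyloxy)benzoyl chloride | O=C(Cl)c1ccc(OCc2ccccc2)cc1 | starting material
4 | 2-acetyl-3,5-bis(benzyloxy)phenyl 4-(benzyloxy)benzoate | CC(=O)c1c(OC(=O)c2ccc(OCc3ccccc3)cc2)cc(OCc2ccccc2)cc1OCc1ccccc1 | intermediate
5 | 3,5-bis(benzyloxy)-2-(bromoacetyl)phenyl 4-(benzyloxy)benzoate | O=C(CBr)c1c(OC(=O)c2ccc(OCc3ccccc3)cc2)cc(OCc2ccccc2)cc1OCc1ccccc1 | intermediate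
6 | 4-hydroxybenzaldehyde | O=Cc1ccc(O)cc1 | starting material
7 | 4-(1,3-dioxolan-2-yl)phenol | Oc1ccc(C2OCCO2)cc1 | intermediate
8 | 3,5-bis(benzyloxy)-2-{[4-(1,3-dioxolan-2-yl)phenoxy]acetyl}phenyl 4-(benzyloxy)benzoate | O=C(COc1ccc(C2OCCO2)cc1)c1c(OC(=O)c2ccc(OCc3ccccc3)cc2)cc(OCc2ccccc2)cc1OCc1ccccc1 | intermediate
9 | 1-[2,4-bis(benzyloxy)-6-hydroxyphenyl]-3-[4-(benzyloxy)phenyl]-2-[4-(1,3-dioxolan-2-yl)phenoxy]propane-1,3-dione (racemic) | O=C(c1ccc(OCc2ccccc2)cc1)C(Oc1ccc(C2OCCO2)cc1)C(=O)c1c(O)cc(OCc2ccccc2)cc1OCc1ccccc1 | intermediate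
10 | 4-{[5,7-bis(benzyloxy)-2-(4-benzyloxyphenyl)-4-oxo-4H-chromen-3-yl]oxy}benzaldehyde | O=Cc1ccc(Oc2c(-c3ccc(OCc4ccccc4)cc3)oc3cc(OCc4ccccc4)cc(OCc4ccccc4)c3c2=O)cc1 | intermediate
11 | Danishefsky's diene, (E)-1-methoxy-3-(trimethylsilyloxy)buta-1,3-diene | CO/C=C/C(=C)O[Si](C)(C)C | starting material
12 | (1E,5S)-1-methoxy-5-[4-(TBK-oxy)phenyl]-5-(trimethylsilyloxy)pent-1-en-3-one | CO/C=C/C(=O)C[C@H](O[Si](C)(C)C)c1ccc(Oc2c(-c3ccc(OCc4ccccc4)cc3)oc3cc(OCc4ccccc4)cc(OCc4ccccc4)c3c2=O)cc1 | intermediate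
13 | (2S)-2-[4-(TBK-oxy)phenyl]-2,3-dihydro-4H-pyran-4-one | O=C1C=CO[C@H](c2ccc(Oc3c(-c4ccc(OCc5ccccc5)cc4)oc4cc(OCc5ccccc5)cc(OCc5ccccc5)c4c3=O)cc2)C1 | intermediate
14 | 2,2,6-trimethyl-4H-1,3-dioxin-4-one | CC1=CC(=O)OC(C)(C)O1 | starting material
15 | trimethyl[(2,2-dimethyl-6-methylidene-6H-1,3-dioxin-4-yl)oxy]silane | C=C1C=C(O[Si](C)(C)C)OC(C)(C)O1 | intermediate
16 | (2S,6R)-6-[(2,2-dimethyl-4-oxo-4H-1,3-dioxin-6-yl)methyl]-2-[4-(TBK-oxy)phenyl]-4-(trimethylsilyloxy)-3,6-dihydro-2H-pyran | C[Si](C)(C)OC1=C[C@@H](CC2=CC(=O)OC(C)(C)O2)O[C@H](c2ccc(Oc3c(-c4ccc(OCc5ccccc5)cc4)oc4cc(OCc5ccccc5)cc(OCc5ccccc5)c4c3=O)cc2)C1 | intermediate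
17 | (2S)-6-[(2,2-dimethyl-4-oxo-4H-1,3-dioxin-6-yl)methyl]-2-[4-(TBK-oxy)phenyl]-2,3-dihydro-4H-pyran-4-one | O=C1C=C(CC2=CC(=O)OC(C)(C)O2)O[C@H](c2ccc(Oc3c(-c4ccc(OCc5ccccc5)cc4)oc4cc(OCc5ccccc5)cc(OCc5ccccc5)c4c3=O)cc2)C1 | intermediate
18 | (2S)-6-(2,4-dioxobut-3-en-1-yl)-2-[4-(TBK-oxy)phenyl]-2,3-dihydro-4H-pyran-4-one (acylketene) | O=C=CC(=O)CC1=CC(=O)C[C@@H](c2ccc(Oc3c(-c4ccc(OCc5ccccc5)cc4)oc4cc(OCc5ccccc5)cc(OCc5ccccc5)c4c3=O)cc2)O1 | intermediate
19 | (2S)-5,7-dihydroxy-2-[4-(TBK-oxy)phenyl]-2,3-dihydro-4H-chromen-4-one | Oc1cc(O)c2c(c1)O[C@H](c1ccc(Oc3c(-c4ccc(OCc5ccccc5)cc4)oc4cc(OCc5ccccc5)cc(OCc5ccccc5)c4c3=O)cc1)CC2=O | intermediate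
20 | (2S)-5-hydroxy-7-methoxy-2-[4-(TBK-oxy)phenyl]-2,3-dihydro-4H-chromen-4-one | COc1cc(O)c2c(c1)O[C@H](c1ccc(Oc3c(-c4ccc(OCc5ccccc5)cc4)oc4cc(OCc5ccccc5)cc(OCc5ccccc5)c4c3=O)cc1)CC2=O | intermediate
21 | (2S)-2-(4-{[5,7-dihydroxy-2-(4-hydroxyphenyl)-4-oxo-4H-chromen-3-yl]oxy}phenyl)-5-hydroxy-7-methoxy-2,3-dihydro-4H-chromen-4-one | COc1cc(O)c2c(c1)O[C@H](c1ccc(Oc3c(-c4ccc(O)cc4)oc4cc(O)cc(O)c4c3=O)cc1)CC2=O | target

**Step count and risks**

Total step count: 14. Longest linear sequence: 12 steps (steps 1–3, 5–8 and 10–14); steps 4 and 9 are side branches.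

Steps most likely to fail:

1. Step 12 (the proposed new method). The acylketene may be consumed by dimerisation or by intermolecular acylation of phenols before the C4a–C5 bond forms, or long heating may start to open the flavanone. Fallback with known chemistry, from 17 back to 19: 17 is heated in toluene with methanol, so that the acylketene is trapped by the alcohol as the β-keto ester methyl 4-{(2S)-4-oxo-2-[4-(TBK-oxy)phenyl]-3,4-dihydro-2H-pyran-6-yl}-3-oxobutanoate F1. F1 is then closed with Mg(OMe)2 in MeOH at low temperature by the Claisen cyclisation known for 3,5,7-tricarbonyl esters giving acylphloroglucinols: C4a attacks the ester and methanol is lost, giving 19. The cyclisation is quenched cold with acid to limit base-induced ring opening.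

2. Step 8 (key step). Titanium may be sequestered by the flavone carbonyl, so that turnover stalls and the unselective background addition erodes the enantioface selection. Fallback, from 10 back to 13: hydrogen-bond catalysis replaces the Lewis acid. Aldehyde 10 is combined with 1-(dimethylamino)-3-(tert-butyldimethylsilyloxy)buta-1,3-diene and a tetra(1-naphthyl) TADDOL (the enantiomer that gives (S)) in toluene at −40 °C. This forms the aminal cycloadduct (2S)-4-(tert-butyldimethylsilyloxy)-6-(dimethylamino)-2-[4-(TBK-oxy)phenyl]-3,6-dihydro-2H-pyran F2, and acetyl chloride at −78 °C then eliminates the amine and the silyl group to give 13.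

3. Step 3. Electrophilic bromination of the alkoxy-rich ring, or HBr-induced loss of benzyl groups, may compete with α-bromination. Fallback, from 4 back to 10, which avoids any α-halogenation and forms the C3–O–aryl bond last:
   - Ester 4 undergoes Baker–Venkataraman rearrangement (KOH, pyridine, 50 °C) to 1-[2,4-bis(benzyloxy)-6-hydroxyphenyl]-3-[4-(benzyloxy)phenyl]propane-1,3-dione F3.
   - NaOAc/AcOH cyclodehydration gives 5,7-bis(benzyloxy)-2-[4-(benzyloxy)phenyl]-4H-chromen-4-one F4.
   - Dimethyldioxirane in acetone/CH2Cl2 gives the 2,3-epoxide of that flavone F5, which a trace of TsOH opens to 5,7-bis(benzyloxy)-2-[4-(benzyloxy)phenyl]-3-hydroxy-4H-chromen-4-one F6.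
   - SNAr of F6 on 4-fluorobenzaldehyde (K2CO3, DMF, 100 °C, argon) gives 10.

Further compounds
F1 | step 12 | methyl 4-{(2S)-4-oxo-2-[4-(TBK-oxy)phenyl]-3,4-dihydro-2H-pyran-6-yl}-3-oxobutanoate | COC(=O)CC(=O)CC1=CC(=O)C[C@@H](c2ccc(Oc3c(-c4ccc(OCc5ccccc5)cc4)oc4cc(OCc5ccccc5)cc(OCc5ccccc5)c4c3=O)cc2)O1
F2 | step 8 | (2S)-4-(tert-butyldimethylsilyloxy)-6-(dimethylamino)-2-[4-(TBK-oxy)phenyl]-3,6-dihydro-2H-pyran (C6 epimers) | CN(C)C1C=C(O[Si](C)(C)C(C)(C)C)C[C@@H](c2ccc(Oc3c(-c4ccc(OCc5ccccc5)cc4)oc4cc(OCc5ccccc5)cc(OCc5ccccc5)c4c3=O)cc2)O1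
F3 | step 3 | 1-[2,4-bis(benzyloxy)-6-hydroxyphenyl]-3-[4-(benzyloxy)phenyl]propane-1,3-dione | O=C(CC(=O)c1c(O)cc(OCc2ccccc2)cc1OCc1ccccc1)c1ccc(OCc2ccccc2)cc1
F4 | step 3 | 5,7-bis(benzyloxy)-2-[4-(benzyloxy)phenyl]-4H-chromen-4-one | O=c1cc(-c2ccc(OCc3ccccc3)cc2)oc2cc(OCc3ccccc3)cc(OCc3ccccc3)c12
F5 | step 3 | 5,7-bis(benzyloxy)-2-[4-(benzyloxy)phenyl]-2,3-epoxy-2,3-dihydro-4H-chromen-4-one (racemic) | O=C1C2OC2(c2ccc(OCc3ccccc3)cc2)Oc2cc(OCc3ccccc3)cc(OCc3ccccc3)c21
F6 | step 3 | 5,7-bis(benzyloxy)-2-[4-(benzyloxy)phenyl]-3-hydroxy-4H-chromen-4-one | O=c1c(O)c(-c2ccc(OCc3ccccc3)cc2)oc2cc(OCc3ccccc3)cc(OCc3ccccc3)c12
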